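**Assumptions.** Read from the SMILES, the chroman C2 is (R) and the carbinol is (R). Acid-promoted opening of the tertiary epoxide by the phenol (Step 10) is assumed to proceed by inversion at the tertiary carbon (anti, SN2-like, 6-exo).

## Retrosynthetic overview
1. The last steps are a B-alkyl Suzuki coupling of the hydroborated 2-vinylchroman **13** with the (E,E)-vinyl iodide **26**, then TBAF removal of both silyl groups.
2. The vinyl iodide **26** comes from two Zr-catalysed carboaluminations of terminal alkynes, joined by a Negishi coupling to a homopropargylzinc reagent. The (R)-carbinol comes from enzymatic (ketoreductase) reduction of the TMS-ynone **16**, and the prenyl group is installed by cross-metathesis.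
3. The chroman **13** comes from the aldehyde **12** by Wittig methylenation. **12** comes from NaIO4 cleavage of the diol formed when a Sharpless epoxy alcohol is opened by the phenol (6-exo, inversion at the tertiary carbon).
4. The aromatic ring is present from the start (from 2-methylhydroquinone), and the pyran ring closes in Step 10. C2 is set by the Sharpless epoxidation (first stereocenter) and C9' by the ketoreductase.

## Forward route

**Step 1**
Reactants: **1** 2-methylbenzene-1,4-diol
Product: **2** 2-methyl-4-(triisopropylsilyloxy)phenol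
Conditions: TIPSCl, imidazole, DMF, 0 °C → rt
Reagents that add atoms: TIPSCl, CC(C)[Si](Cl)(C(C)C)C(C)C
Why: Silylation occurs at the less hindered 4-OH (the 1-OH is flanked by the methyl); the regioisomer and bis-silyl ether are removed by chromatography.

**Step 2**
Reactants: **2**
Product: **3** 2-hydroxy-3-methyl-5-(TIPSO)benzaldehyde
Conditions: MgCl2, Et3N, (CH2O)n, MeCN, 80 °C
Reagents that add atoms: paraformaldehyde, C=O
Why: Casnati–Skattebøl Mg-phenoxide-directed ortho-formylation can only occur at C6, the single free ortho position.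

**Step 3**
Reactants: **3**
Product: **4** (E)-4-[2-hydroxy-3-methyl-5-(TIPSO)phenyl]but-3-en-2-one
Conditions: LiCl, DBU, MeCN, rt
Reagents that add atoms: dimethyl (2-oxopropyl)phosphonate, COP(=O)(OC)CC(C)=O
Why: Masamune–Roush Horner–Wadsworth–Emmons olefination gives the E-enone selectively under base mild enough to spare the aryl silyl ether.

**Step 4**
Reactants: **4**
Product: **5** 4-[2-hydroxy-3-methyl-5-(TIPSO)phenyl]butan-2-one
Conditions: H2 (1 atm), 10% Pd/C, EtOAc, rt
Reagents that add atoms: none
Why: Catalytic hydrogenation reduces only the conjugated C=C; the ketone, phenol and aryl TIPS ether are untouched.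

**Step 5**
Reactants: **5**
Product: **6** 4-[2-(benzyloxy)-3-methyl-5-(TIPSO)phenyl]butan-2-one
Conditions: BnBr, Cs2CO3, DMF, rt
Reagents that add atoms: benzyl bromide, BrCc1ccccc1
Why: Williamson O-alkylation masks the phenol that will form the ring oxygen so that it does not interfere with the Ti-catalysed epoxidation.

**Step 6**
Reactants: **6**
Product: **7** ethyl (2E)-5-[2-(benzyloxy)-3-methyl-5-(TIPSO)phenyl]-3-methylpent-2-enoate
Conditions: NaH, THF, 0 °C → reflux
Reagents that add atoms: triethyl phosphonoacetate, CCOC(=O)CP(=O)(OCC)OCC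
Why: Horner–Wadsworth–Emmons olefination of the methyl ketone favours the E-enoate (E:Z about 5–8:1), and the E isomer is isolated by chromatography.

**Step 7**
Reactants: **7**
Product: **8** (2E)-5-[2-(benzyloxy)-3-methyl-5-(TIPSO)phenyl]-3-methylpent-2-en-1-ol
Conditions: DIBAL-H, CH2Cl2, –78 → 0 °C
Reagents that add atoms: none
Why: DIBAL reduces the ester to the allylic alcohol without touching the benzyl or silyl ethers, and the olefin geometry is retained.

**Step 8**
Reactants: **8**
Product: **9** {(2R,3R)-3-[2-(2-benzyloxy-3-methyl-5-TIPSO-phenyl)ethyl]-3-methyloxiran-2-yl}methanol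
Conditions: Ti(OiPr)4 (10 mol%), D-(–)-DET (12 mol%), TBHP, 3 Å MS, CH2Cl2, –20 °C
Reagents that add atoms: tert-butyl hydroperoxide, CC(C)(C)OO (supplies the epoxide O)
Why: Sharpless asymmetric epoxidation of a geraniol-type (E)-trisubstituted allylic alcohol; D-tartrate delivers oxygen to the face giving the (2R,3R)-epoxide, which sets the future C2 (first stereocenter, asymmetric catalysis).

**Step 9**
Reactants: **9**
Product: **10** {(2R,3R)-3-[2-(2-hydroxy-3-methyl-5-TIPSO-phenyl)ethyl]-3-methyloxiran-2-yl}methanol
Conditions: H2 (1 atm), 10% Pd/C, cat. NaHCO3, EtOAc, rt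
Reagents that add atoms: none
Why: Neutral hydrogenolysis removes the aryl benzyl ether and leaves the non-benzylic epoxide and the silyl ether intact; no phenoxide is generated, which would open the epoxide at the wrong carbon.

**Step 10**
Reactants: **10**
Product: **11** (1R)-1-[(2S)-2,8-dimethyl-6-(TIPSO)chroman-2-yl]ethane-1,2-diol
Conditions: CSA (10 mol%), CH2Cl2 (0.02 M), 0 °C → rt
Reagents that add atoms: none (isomerization)
Why: Acid-promoted intramolecular epoxide opening by the phenol is 6-exo at the tertiary carbon, which is favoured over 7-endo attack, and it proceeds with inversion. The epoxide C2 (R) therefore becomes the chroman C2 with the target's spatial configuration, and the pyran ring forms here.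

**Step 11**
Reactants: **11**
Product: **12** (2S)-2,8-dimethyl-6-(TIPSO)chroman-2-carbaldehyde
Conditions: NaIO4, THF/H2O, rt
Reagents that add atoms: none
Why: Malaprade cleavage of the vicinal diol gives the aldehyde and destroys the now-unneeded carbinol stereocenter; the quaternary C2 is untouched.

**Step 12**
Reactants: **12**
Product: **13** (2S)-2-ethenyl-2,8-dimethyl-6-(TIPSO)chroman
Conditions: Ph3P+CH3 Br–, KOtBu, THF, 0 °C → rt
Reagents that add atoms: methyltriphenylphosphonium bromide, C[P+](c1ccccc1)(c1ccccc1)c1ccccc1.[Br-] (supplies CH2)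
Why: Wittig methylenation of the non-enolizable α-quaternary aldehyde gives the vinyl group with no epimerization possible at C2. The descriptor stays S.

**Step 13**
Reactants: **14** 3-(trimethylsilyl)propynal
Product: **15** (±)-1-(trimethylsilyl)hex-5-en-1-yn-3-ol
Conditions: allylMgBr, THF, –78 °C
Reagents that add atoms: allylmagnesium bromide, C=CC[Mg]Br
Why: 1,2-Grignard addition to the ynal; the racemate is harmless because the carbinol is oxidized in the next step.

**Step 14**
Reactants: **15**
Product: **16** 1-(trimethylsilyl)hex-5-en-1-yn-3-one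
Conditions: Dess–Martin periodinane, NaHCO3, CH2Cl2, 0 °C
Reagents that add atoms: none
Why: Buffered, neutral oxidation avoids isomerization of the β,γ-alkene into conjugation.

**Step 15**
Reactants: **16**
Product: **17** (3R)-1-(trimethylsilyl)hex-5-en-1-yn-3-ol
Conditions: (R)-selective ketoreductase (NADPH-dependent alcohol dehydrogenase, an oxidoreductase; chosen from a KRED panel), NADP+ (cat.), iPrOH (15% v/v, cofactor recycling), KPi pH 7.0, 5% DMSO, 30 °C
Reagents that add atoms: none (hydride from NADPH, proton from water)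
Why: The enzyme delivers hydride to one enantiotopic face of the ynone, setting C9' as (R) with high ee; TMS-ynones are established substrates for such reductions.

**Step 16**
Reactants: **17**
Product: **18** tert-butyldimethyl{[(3R)-1-(trimethylsilyl)hex-5-en-1-yn-3-yl]oxy}silane
Conditions: TBSCl, imidazole, DMF, rt
Reagents that add atoms: TBSCl, C[Si](C)(Cl)C(C)(C)C
Why: Silylation protects the alcohol without touching the stereocenter.

**Step 17**
Reactants: **18**
Product: **19** tert-butyldimethyl{[(3R)-6-methyl-1-(trimethylsilyl)hept-5-en-1-yn-3-yl]oxy}silane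
Conditions: Hoveyda–Grubbs II (5 mol%), 2-methyl-2-butene (20 equiv), CH2Cl2, 40 °C, sealed tube
Reagents that add atoms: 2-methyl-2-butene, CC=C(C)C (supplies =CMe2; propene is lost)
Why: Cross-metathesis of the terminal alkene with excess 2-methyl-2-butene installs the prenyl terminus.

**Step 18**
Reactants: **19**
Product: **20** tert-butyldimethyl{[(3R)-6-methylhept-5-en-1-yn-3-yl]oxy}silane
Conditions: K2CO3, MeOH, rt
Reagents that add atoms: none
Why: Base-mediated C–Si cleavage frees the terminal alkyne and leaves the TBS ether.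

**Step 19**
Reactants: **20**
Product: **21** tert-butyl{[(1E,3R)-1-iodo-2,6-dimethylhepta-1,5-dien-3-yl]oxy}dimethylsilane
Conditions: (i) Me3Al, Cp2ZrCl2, ClCH2CH2Cl, 0 °C → rt; (ii) I2, THF, –30 → 0 °C
Reagents that add atoms: trimethylaluminum, C[Al](C)C (supplies CH3); iodine, II
Why: Negishi Zr-catalysed syn-methylalumination of the terminal alkyne places Me on the internal carbon, and iodinolysis with retention gives the E-trisubstituted vinyl iodide; the alkenes and C9' are untouched.

**Step 20**
Reactants: **22** 4-(trimethylsilyl)but-3-yn-1-ol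
Product: **23** (4-iodobut-1-yn-1-yl)trimethylsilane
Conditions: PPh3, I2, imidazole, CH2Cl2/Et2O, 0 °C
Reagents that add atoms: iodine, II
Why: Appel iodination converts the primary alcohol to the iodide needed for zinc insertion.

**Step 21**
Reactants: **21**; **23**
Product: **24** tert-butyldimethyl{[(5E,7R)-6,10-dimethyl-1-(trimethylsilyl)undeca-5,9-dien-1-yn-7-yl]oxy}silane
Conditions: (i) Zn, LiCl, cat. TMSCl/BrCH2CH2Br, THF, 25 °C (23 → alkylzinc); (ii) **21**, Pd(PPh3)4 (5 mol%), THF, 25 °C
Reagents that add atoms: none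
Why: Negishi sp3–sp2 coupling of the homopropargylzinc with the vinyl iodide forms C6'–C7' with retention of the E geometry.

**Step 22**
Reactants: **24**
Product: **25** tert-butyldimethyl{[(5E,7R)-6,10-dimethylundeca-5,9-dien-1-yn-7-yl]oxy}silane
Conditions: K2CO3, MeOH, rt
Reagents that add atoms: none
Why: Selective desilylation of the alkynyl TMS group; the alkyl TBS ether survives.

**Step 23**
Reactants: **25**
Product: **26** tert-butyl{[(1E,5E,7R)-1-iodo-2,6,10-trimethylundeca-1,5,9-trien-7-yl]oxy}dimethylsilane
Conditions: (i) Me3Al, Cp2ZrCl2, ClCH2CH2Cl, 0 °C → rt; (ii) I2, THF, –30 → 0 °C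
Reagents that add atoms: trimethylaluminum, C[Al](C)C; iodine, II
Why: Syn-carboalumination followed by iodinolysis again gives an E-vinyl iodide (the C3'=C4' geometry); Zr/Al does not carbometalate the trisubstituted alkenes.

**Step 24**
Reactants: **13**; **26**
Product: **27** (2R)-2-[(3E,7E,9R)-9-(TBSO)-4,8,12-trimethyltrideca-3,7,11-trien-1-yl]-2,8-dimethyl-6-(TIPSO)chroman
Conditions: (i) 9-BBN dimer (1.1 equiv of B–H), THF, 25 → 50 °C, on **13**; (ii) **26**, Pd(dppf)Cl2 (10 mol%), K3PO4 (aq.), THF, 25 °C
Reagents that add atoms: none (boron is lost)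
Why: Terminal hydroboration gives the primary alkyl-9-BBN, and Suzuki–Miyaura B-alkyl coupling joins C2'–C3' with retention of alkene geometry; C2 is quaternary and cannot epimerize.

**Step 25**
Reactants: **27**
Product: **28** sargachromanol C
Conditions: TBAF (4 equiv), THF, 0 → 35 °C
Reagents that add atoms: none
Why: Fluoride cleaves the aryl TIPS ether and the secondary TBS ether in one step; neither stereocenter nor any alkene is affected.

## Compound list
1 | 2-methylbenzene-1,4-diol | Cc1cc(O)ccc1O | starting material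
2 | 2-methyl-4-(TIPSO)phenol | Cc1cc(O[Si](C(C)C)(C(C)C)C(C)C)ccc1O | intermediate
3 | 2-hydroxy-3-methyl-5-(TIPSO)benzaldehyde | Cc1cc(O[Si](C(C)C)(C(C)C)C(C)C)cc(C=O)c1O | intermediate
4 | (E)-enone | CC(=O)/C=C/c1cc(O[Si](C(C)C)(C(C)C)C(C)C)cc(C)c1O | intermediate
5 | saturated ketone | CC(=O)CCc1cc(O[Si](C(C)C)(C(C)C)C(C)C)cc(C)c1O | intermediate
6 | O-benzyl ketone | CC(=O)CCc1cc(O[Si](C(C)C)(C(C)C)C(C)C)cc(C)c1OCc1ccccc1 | intermediate
7 | (E)-enoate | CCOC(=O)/C=C(\C)CCc1cc(O[Si](C(C)C)(C(C)C)C(C)C)cc(C)c1OCc1ccccc1 | intermediate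
8 | (E)-allylic alcohol | OC/C=C(\C)CCc1cc(O[Si](C(C)C)(C(C)C)C(C)C)cc(C)c1OCc1ccccc1 | intermediate
9 | (2R,3R)-epoxy alcohol (OBn) | OC[C@H]1O[C@]1(C)CCc1cc(O[Si](C(C)C)(C(C)C)C(C)C)cc(C)c1OCc1ccccc1 | intermediate
10 | (2R,3R)-epoxy phenol | OC[C@H]1O[C@]1(C)CCc1cc(O[Si](C(C)C)(C(C)C)C(C)C)cc(C)c1O | intermediate
11 | chroman diol (1R,2'S) | OC[C@@H](O)[C@]1(C)CCc2cc(O[Si](C(C)C)(C(C)C)C(C)C)cc(C)c2O1 | intermediate
12 | chroman-2-carbaldehyde (2S) | O=C[C@]1(C)CCc2cc(O[Si](C(C)C)(C(C)C)C(C)C)cc(C)c2O1 | intermediate
13 | 2-vinylchroman (2S) | C=C[C@]1(C)CCc2cc(O[Si](C(C)C)(C(C)C)C(C)C)cc(C)c2O1 | intermediate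
14 | 3-(trimethylsilyl)propynal | C[Si](C)(C)C#CC=O | starting material
15 | (±)-TMS-hexenynol | C=CCC(O)C#C[Si](C)(C)C | intermediate
16 | TMS-hexenynone | C=CCC(=O)C#C[Si](C)(C)C | intermediate
17 | (3R)-TMS-hexenynol | C=CC[C@@H](O)C#C[Si](C)(C)C | intermediate
18 | TBS ether of 17 | C=CC[C@@H](O[Si](C)(C)C(C)(C)C)C#C[Si](C)(C)C | intermediate
19 | prenyl TBS ether | CC(C)=CC[C@@H](O[Si](C)(C)C(C)(C)C)C#C[Si](C)(C)C | intermediate
20 | terminal alkyne | CC(C)=CC[C@@H](O[Si](C)(C)C(C)(C)C)C#C | intermediate
21 | vinyl iodide | CC(C)=CC[C@@H](O[Si](C)(C)C(C)(C)C)/C(C)=C/I | intermediate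
22 | 4-(trimethylsilyl)but-3-yn-1-ol | C[Si](C)(C)C#CCCO | starting material
23 | (4-iodobut-1-ynyl)trimethylsilane | C[Si](C)(C)C#CCCI | intermediate
24 | TMS-enyne | CC(C)=CC[C@@H](O[Si](C)(C)C(C)(C)C)/C(C)=C/CCC#C[Si](C)(C)C | intermediate
25 | terminal enyne | CC(C)=CC[C@@H](O[Si](C)(C)C(C)(C)C)/C(C)=C/CCC#C | intermediate
26 | dienyl vinyl iodide | CC(C)=CC[C@@H](O[Si](C)(C)C(C)(C)C)/C(C)=C/CC/C(C)=C/I | intermediate
27 | fully protected sargachromanol C | CC(C)=CC[C@@H](O[Si](C)(C)C(C)(C)C)/C(C)=C/CC/C(C)=C/CC[C@]1(C)CCc2cc(O[Si](C(C)C)(C(C)C)C(C)C)cc(C)c2O1 | intermediate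
28 | sargachromanol C | CC(C)=CC[C@@H](O)/C(C)=C/CC/C(C)=C/CC[C@]1(C)CCc2cc(O)cc(C)c2O1 | target

## Step count
- Total steps: 25.
- Longest linear sequence: 14 steps (1 → 12, then 24, 25). The alkyne/KRED branch is 12 steps to the end, through 13–19, 21–23, 24 and 25.

## Three steps most likely to fail
1. **Step 10 (phenol opening of the tertiary epoxide).**
   - Risk: partial SN1 racemization, elimination, or indane formation.
   - Fallback: make racemic **12** by the same sequence from a racemic epoxide (mCPBA), reduce it to the primary alcohol, resolve with Pseudomonas lipase and vinyl acetate, and re-oxidize with DMP.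
2. **Step 15 (ketoreductase reduction of the β,γ-unsaturated TMS-ynone).**
   - Risk: low conversion, substrate instability in buffer, or insufficient ee.
   - Fallback: Noyori–Ikariya transfer hydrogenation of **16** (RuCl[TsDPEN](p-cymene), HCO2H/Et3N, using the catalyst enantiomer that gives R), or CAL-B kinetic resolution of **15**.
3. **Step 24 (hindered B-alkyl Suzuki coupling).**
   - Risk: slow hydroboration or coupling next to the quaternary center, or protodeboronation.
   - Fallback: hydrozirconate **13** with Cp2Zr(H)Cl, transmetalate to ZnCl2, and do a Negishi coupling with **26**.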